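**Retrosynthetic overview**
Numbering: C1 is the exocyclic CH2; ring A is C2–C7 (C5 CHBr, C6 CMe2, C7 spiro); ring B is C7–C12 (C10 carbinol, C11 CHBr).
The strategy rests on the spiro carbon C7, which lies between the carbonyl-level C2 of ring A and C12 of ring B. Ring B is therefore cut at C7–C8 and C11–C12 into a ring A 2-hydroxymethylene ketone (C7 nucleophile, C12 aldehyde) and methyl vinyl ketone (C8–C11).
Late stage: C2=CH2 from the C2 ketone; the C10/C11 bromohydrin from the C10=C11 alkene by syn-dioxygenation on the C2 face, cyclic sulfate and bromide (inversion at C11); C5–Br from the C5 alcohol with inversion; C10–CH3 by enol triflate coupling.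
The ring A precursor comes from 3-ethoxycyclohex-2-en-1-one by asymmetric α′-hydroxylation, carbonyl transposition with methyl addition, cuprate addition and regiospecific C7 formylation.
Ring A is carried from the starting enone; ring B is the only ring formed, in step 6.

Key step: step 6

Remark 1: the (+)-antipode of (camphorsulfonyl)oxaziridine is assumed to give the 6R alcohol 3; if the sense is opposite, the (−)-reagent is used and nothing else changes.
Remark 2: the cupreidine-derived catalyst in step 6 is assumed to be matched with the 4R silyl ether; if the cupreine-derived pseudoenantiomer is matched, it replaces it.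

**Step 1**
Reactants: 1 3-ethoxycyclohex-2-en-1-one
Product: 3 (6R)-3-ethoxy-6-hydroxycyclohex-2-en-1-one, via lithium dienolate 2 (not isolated)
Conditions: LiN(i-Pr)2, THF, −78 °C; then (+)-(camphorsulfonyl)oxaziridine, −78 °C
Reagents that add atoms: (+)-(camphorsulfonyl)oxaziridine CC1(C)C2CCC13CS(=O)(=O)N4OC34C2
Why: Kinetic α′-deprotonation gives the cross-conjugated dienolate, and asymmetric enolate hydroxylation with the chiral N-sulfonyloxaziridine should deliver oxygen to one enolate face, which sets the future C5 carbinol centre by reagent control.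

**Step 2**
Reactants: 3 (6R)-3-ethoxy-6-hydroxycyclohex-2-en-1-one
Product: 4 (6R)-6-(tert-butyldimethylsilyloxy)-3-ethoxycyclohex-2-en-1-one
Conditions: TBSCl, imidazole, DMF, rt
Reagents that add atoms: tert-butyldimethylsilyl chloride CC(C)(C)[Si](C)(C)Cl
Why: Standard silylation of the secondary α-hydroxy ketone should protect the carbinol under weakly basic conditions that do not epimerise the stereocentre.

**Step 3**
Reactants: 4 (6R)-6-(tert-butyldimethylsilyloxy)-3-ethoxycyclohex-2-en-1-one
Product: 6 (4R)-4-(tert-butyldimethylsilyloxy)-3-methylcyclohex-2-en-1-one, via lithium alkoxide 5 (not isolated)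
Conditions: MeLi, THF, −78 °C; then 1 M HCl, THF, 0 °C
Reagents that add atoms: methyllithium [Li]C; water O
Why: 1,2-Addition of MeLi to the vinylogous ester followed by acid hydrolysis with loss of water (Stork–Danheiser transposition) should move the carbonyl to the former alkoxy carbon and place a methyl group on the future C6, with the silyloxy centre untouched.

**Step 4**
Reactants: 6 (4R)-4-(tert-butyldimethylsilyloxy)-3-methylcyclohex-2-en-1-one
Product: 7 tert-butyl{[(1R)-2,2-dimethyl-4-(trimethylsilyloxy)cyclohex-3-en-1-yl]oxy}dimethylsilane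
Conditions: Me2CuLi, TMSCl, THF, −78 → −30 °C; Et3N
Reagents that add atoms: lithium dimethylcuprate [Li+].C[Cu-]C; chlorotrimethylsilane C[Si](C)(C)Cl
Why: Cuprate conjugate addition to the β-methyl enone should build the C6 gem-dimethyl group, and O-silylation of the resulting enolate fixes the enol double bond at C2=C7, toward the hindered carbon (no new stereocentre).

**Step 5**
Reactants: 7 tert-butyl{[(1R)-2,2-dimethyl-4-(trimethylsilyloxy)cyclohex-3-en-1-yl]oxy}dimethylsilane; 8 2,2,2-trifluoroethyl formate
Product: 10 (2Z,4R)-4-(tert-butyldimethylsilyloxy)-2-(hydroxymethylene)-3,3-dimethylcyclohexan-1-one, via lithium enolate 9 (not isolated)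
Conditions: MeLi, THF, 0 °C; then 8, −78 °C
Reagents that add atoms: none
Why: MeLi cleaves the silyl enol ether to the regiodefined lithium enolate, and the activated formate should C-formylate it at C7 (crossed Claisen condensation) faster than the enolate can equilibrate to the less hindered side, the product resting as the chelated hydroxymethylene tautomer.

**Step 6**
Reactants: 10 (2Z,4R)-4-(tert-butyldimethylsilyloxy)-2-(hydroxymethylene)-3,3-dimethylcyclohexan-1-one; 11 methyl vinyl ketone
Product: 13 (4R,6S)-4-(tert-butyldimethylsilyloxy)-5,5-dimethylspiro[5.5]undec-7-ene-1,9-dione, via Michael adduct 12 (not isolated)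
Conditions: 11 (1.5 equiv), 9-O-(9-phenanthryl)cupreidine (10 mol %), CH2Cl2, −20 °C; then pyrrolidine (0.3 equiv), AcOH (0.3 equiv), 35 °C
Reagents that add atoms: none
Why: The quinuclidine nitrogen of the catalyst deprotonates the acidic enol of 10 while its phenolic hydroxyl hydrogen-bonds to 11, and the ion-paired enolate adds through C7 to the β-carbon of 11 (C7–C8), an organocatalytic Michael addition of a cyclic 1,3-dicarbonyl compound to a vinyl ketone that gives the 2-formyl-2-(3-oxobutyl) ketone 12. Pyrrolidinium acetate then turns the methyl ketone into its terminal enamine, which attacks the C12 aldehyde and loses water (C11=C12), the aldol condensation stage of a Robinson-type spiroannulation. Ring B closes in the 6-(enolendo)-exo-trig mode. The only new stereocentre, the quaternary spiro carbon C7, is set in the Michael step by the catalyst, which shields one face of the planar enolate; the C5 silyloxy centre is a remote second control element, and the catalyst pseudoenantiomer is chosen so that both act in the same sense. The step needs C-alkylation at the hindered C7, face selectivity there, and aldol closure on C12 and not on C2: the small acidic enol and the unhindered acceptor should secure the first, the catalyst the second, and the much higher electrophilicity of the aldehyde beside a C2 ketone flanked by the quaternary C7 the third.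

**Step 7**
Reactants: 13 (4R,6S)-4-(tert-butyldimethylsilyloxy)-5,5-dimethylspiro[5.5]undec-7-ene-1,9-dione
Product: 14 (4R,6S)-4-(tert-butyldimethylsilyloxy)-5,5-dimethyl-9-(triethylsilyloxy)spiro[5.5]undec-8-en-1-one
Conditions: Et3SiH, RhCl(PPh3)3 (2 mol %), THF, 50 °C
Reagents that add atoms: triethylsilane CC[SiH](CC)CC
Why: Rhodium-catalysed 1,4-hydrosilylation of the enone should deliver hydride to C12 and silicon to oxygen, which fixes the enol double bond at C10=C11 on the arm that came from the aldehyde, while the hindered saturated C2 ketone does not react (no new stereocentre).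

**Step 8**
Reactants: 14 (4R,6S)-4-(tert-butyldimethylsilyloxy)-5,5-dimethyl-9-(triethylsilyloxy)spiro[5.5]undec-8-en-1-one
Product: 15 (4R,6S)-4-(tert-butyldimethylsilyloxy)-5,5-dimethyl-1-oxospiro[5.5]undec-8-en-9-yl trifluoromethanesulfonate
Conditions: CsF, PhNTf2, DME, rt
Reagents that add atoms: N-phenylbis(trifluoromethanesulfonimide) O=S(=O)(N(c1ccccc1)S(=O)(=O)C(F)(F)F)C(F)(F)F
Why: Fluoride cleaves the silyl enol ether and the enolate is O-triflated in place (enolate triflation), so the position of the enol double bond is kept, and the alkyl TBS ether is much slower to cleave.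

**Step 9**
Reactants: 15 (4R,6S)-4-(tert-butyldimethylsilyloxy)-5,5-dimethyl-1-oxospiro[5.5]undec-8-en-9-yl trifluoromethanesulfonate
Product: 16 (4R,6S)-4-(tert-butyldimethylsilyloxy)-5,5,9-trimethylspiro[5.5]undec-8-en-1-one
Conditions: MeZnCl, Pd(PPh3)4 (5 mol %), LiCl, THF, 50 °C
Reagents that add atoms: methylzinc chloride C[Zn]Cl
Why: Negishi coupling of the enol triflate with the methylzinc reagent should install the C10 methyl group and leave the trisubstituted C10=C11 alkene, the organozinc reagent being inert toward the ketone.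

**Step 10**
Reactants: 16 (4R,6S)-4-(tert-butyldimethylsilyloxy)-5,5,9-trimethylspiro[5.5]undec-8-en-1-one
Product: 17 (4R,6S)-4-hydroxy-5,5,9-trimethylspiro[5.5]undec-8-en-1-one
Conditions: TBAF, THF, 40 °C
Reagents that add atoms: none
Why: Fluoride-mediated silyl ether cleavage should free the C5 alcohol without touching a stereocentre.

**Step 11**
Reactants: 17 (4R,6S)-4-hydroxy-5,5,9-trimethylspiro[5.5]undec-8-en-1-one
Product: 18 (4S,6S)-4-bromo-5,5,9-trimethylspiro[5.5]undec-8-en-1-one
Conditions: CBr4, P(n-C8H17)3, toluene, 70 °C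
Reagents that add atoms: carbon tetrabromide BrC(Br)(Br)Br
Why: In this Appel reaction bromide displaces the alkoxyphosphonium group from the rear, so C5 is inverted from R to S, and the small, strongly nucleophilic trialkylphosphine is chosen because the carbinol is neopentylic.

**Step 12**
Reactants: 18 (4S,6S)-4-bromo-5,5,9-trimethylspiro[5.5]undec-8-en-1-one
Product: 20 (4S,6S,8S,9R)-4-bromo-8,9-dihydroxy-5,5,9-trimethylspiro[5.5]undecan-1-one, via hydroxy acetate 19 (not isolated)
Conditions: PhI(OAc)2, BF3·OEt2, AcOH, H2O (3 equiv), rt; then K2CO3, MeOH, rt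
Reagents that add atoms: (diacetoxyiodo)benzene CC(=O)OI(OC(C)=O)c1ccccc1
Why: In this Prévost–Woodward-type syn-dioxygenation with trivalent iodine the iodane should add to the alkene face anti to the C2 carbon (pseudoaxial on ring B because the quaternary C6 takes the equatorial site), acetate opens it from the C2 face, and the acetoxy group then displaces iodobenzene with inversion to a cis-fused dioxolanylium ion that water opens, so both oxygens end syn to C2 (C10 R, C11 S) whichever carbon the first acetate attacks; a direct bromohydrin reaction is avoided because trans-diaxial opening of the bromonium ion would be expected to put bromine on the tertiary C10.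

**Step 13**
Reactants: 20 (4S,6S,8S,9R)-4-bromo-8,9-dihydroxy-5,5,9-trimethylspiro[5.5]undecan-1-one
Product: 22 (4S,6S,8S,9R)-4-bromo-5,5,9-trimethyl-1-oxospiro[5.5]undecane-8,9-diyl cyclic sulfate, via cyclic sulfite 21 (not isolated)
Conditions: SOCl2, Et3N, CH2Cl2, 0 °C; then RuCl3 (1 mol %), NaIO4, MeCN–H2O, 0 °C
Reagents that add atoms: thionyl chloride O=S(Cl)Cl; sodium periodate [Na+].[O-]I(=O)(=O)=O
Why: The cis-diol is closed to the cyclic sulfite and oxidised at sulfur (cyclic sulfate formation), which activates the C11–O bond without touching a stereocentre.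

**Step 14**
Reactants: 22 (4S,6S,8S,9R)-4-bromo-5,5,9-trimethyl-1-oxospiro[5.5]undecane-8,9-diyl cyclic sulfate
Product: 24 (4S,6S,8R,9R)-4,8-dibromo-9-hydroxy-5,5,9-trimethylspiro[5.5]undecan-1-one, via bromo sulfate 23 (not isolated)
Conditions: LiBr, THF, 40 °C; then H2SO4 (cat.), H2O, THF, rt
Reagents that add atoms: lithium bromide [Li+].[Br-]
Why: SN2 opening of the cyclic sulfate by bromide at the secondary C11, from the face opposite its axial C–O bond, should invert C11 (S to R) and leave the tertiary C10–O bond intact, and hydrolysis of the sulfate monoester then frees the trans-diequatorial bromohydrin.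

**Step 15**
Reactants: 24 (4S,6S,8R,9R)-4,8-dibromo-9-hydroxy-5,5,9-trimethylspiro[5.5]undecan-1-one
Product: 25 (2R,3R,6R,8S)-2,8-dibromo-3,7,7-trimethyl-11-methylidenespiro[5.5]undecan-3-ol
Conditions: Cp2TiMe2 (4 equiv), toluene–THF, 70 °C, dark
Reagents that add atoms: dimethyltitanocene C[Ti](C)(C1C=CC=C1)C1C=CC=C1
Why: In this Petasis methylenation the titanium methylidene formed on heating should convert the hindered, enolisable C2 ketone into the exocyclic alkene under non-basic conditions that leave both C–Br bonds and the tertiary alcohol in place (excess reagent allows for the free hydroxyl).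

**Compound list**
1 | 3-ethoxycyclohex-2-en-1-one | CCOC1=CC(=O)CCC1 | starting material
2 | lithium 5-ethoxycyclohexa-1,5-dien-1-olate | CCOC1=CC(O[Li])=CCC1 | intermediate (not isolated)
3 | (6R)-3-ethoxy-6-hydroxycyclohex-2-en-1-one | CCOC1=CC(=O)[C@H](O)CC1 | intermediate
4 | (6R)-6-(tert-butyldimethylsilyloxy)-3-ethoxycyclohex-2-en-1-one | CCOC1=CC(=O)[C@H](O[Si](C)(C)C(C)(C)C)CC1 | intermediate
5 | lithium (6R)-6-(tert-butyldimethylsilyloxy)-3-ethoxy-1-methylcyclohex-2-en-1-olate (both C1 epimers) | CCOC1=CC(C)(O[Li])[C@H](O[Si](C)(C)C(C)(C)C)CC1 | intermediate (not isolated)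
6 | (4R)-4-(tert-butyldimethylsilyloxy)-3-methylcyclohex-2-en-1-one | O=C1C=C(C)[C@H](O[Si](C)(C)C(C)(C)C)CC1 | intermediate
7 | tert-butyl{[(1R)-2,2-dimethyl-4-(trimethylsilyloxy)cyclohex-3-en-1-yl]oxy}dimethylsilane | C[Si](C)(C)OC1=CC(C)(C)[C@H](O[Si](C)(C)C(C)(C)C)CC1 | intermediate
8 | 2,2,2-trifluoroethyl formate | O=COCC(F)(F)F | starting material
9 | lithium (4R)-4-(tert-butyldimethylsilyloxy)-3,3-dimethylcyclohex-1-en-1-olate | [Li]OC1=CC(C)(C)[C@H](O[Si](C)(C)C(C)(C)C)CC1 | intermediate (not isolated)
10 | (2Z,4R)-4-(tert-butyldimethylsilyloxy)-2-(hydroxymethylene)-3,3-dimethylcyclohexan-1-one | O/C=C1\C(=O)CC[C@@H](O[Si](C)(C)C(C)(C)C)C1(C)C | intermediate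
11 | methyl vinyl ketone | CC(=O)C=C | starting material
12 | (1R,3R)-3-(tert-butyldimethylsilyloxy)-2,2-dimethyl-6-oxo-1-(3-oxobutyl)cyclohexane-1-carbaldehyde | O=C1CC[C@@H](O[Si](C)(C)C(C)(C)C)C(C)(C)[C@@]1(C=O)CCC(C)=O | intermediate (not isolated)
13 | (4R,6S)-4-(tert-butyldimethylsilyloxy)-5,5-dimethylspiro[5.5]undec-7-ene-1,9-dione | O=C1CC[C@@H](O[Si](C)(C)C(C)(C)C)C(C)(C)[C@@]12CCC(=O)C=C2 | intermediate
14 | (4R,6S)-4-(tert-butyldimethylsilyloxy)-5,5-dimethyl-9-(triethylsilyloxy)spiro[5.5]undec-8-en-1-one | O=C1CC[C@@H](O[Si](C)(C)C(C)(C)C)C(C)(C)[C@@]12CCC(O[Si](CC)(CC)CC)=CC2 | intermediate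
15 | (4R,6S)-4-(tert-butyldimethylsilyloxy)-5,5-dimethyl-1-oxospiro[5.5]undec-8-en-9-yl trifluoromethanesulfonate | O=C1CC[C@@H](O[Si](C)(C)C(C)(C)C)C(C)(C)[C@@]12CCC(OS(=O)(=O)C(F)(F)F)=CC2 | intermediate
16 | (4R,6S)-4-(tert-butyldimethylsilyloxy)-5,5,9-trimethylspiro[5.5]undec-8-en-1-one | O=C1CC[C@@H](O[Si](C)(C)C(C)(C)C)C(C)(C)[C@@]12CCC(C)=CC2 | intermediate
17 | (4R,6S)-4-hydroxy-5,5,9-trimethylspiro[5.5]undec-8-en-1-one | O=C1CC[C@@H](O)C(C)(C)[C@@]12CCC(C)=CC2 | intermediate
18 | (4S,6S)-4-bromo-5,5,9-trimethylspiro[5.5]undec-8-en-1-one | O=C1CC[C@H](Br)C(C)(C)[C@@]12CCC(C)=CC2 | intermediate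
19 | (4S,6S,8S,9R)-4-bromo-9-hydroxy-5,5,9-trimethyl-1-oxospiro[5.5]undecan-8-yl acetate | O=C1CC[C@H](Br)C(C)(C)[C@@]12CC[C@@](C)(O)[C@@H](OC(C)=O)C2 | intermediate (not isolated)
20 | (4S,6S,8S,9R)-4-bromo-8,9-dihydroxy-5,5,9-trimethylspiro[5.5]undecan-1-one | O=C1CC[C@H](Br)C(C)(C)[C@@]12CC[C@@](C)(O)[C@@H](O)C2 | intermediate
21 | (4S,6S,8S,9R)-4-bromo-5,5,9-trimethyl-1-oxospiro[5.5]undecane-8,9-diyl cyclic sulfite (both configurations at sulfur) | O=C1CC[C@H](Br)C(C)(C)[C@@]12CC[C@@](C)(OS(=O)O3)[C@@H]3C2 | intermediate (not isolated)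
22 | (4S,6S,8S,9R)-4-bromo-5,5,9-trimethyl-1-oxospiro[5.5]undecane-8,9-diyl cyclic sulfate | O=C1CC[C@H](Br)C(C)(C)[C@@]12CC[C@@](C)(OS(=O)(=O)O3)[C@@H]3C2 | intermediate
23 | lithium (4S,6S,8R,9R)-4,8-dibromo-5,5,9-trimethyl-1-oxospiro[5.5]undecan-9-yl sulfate | O=C1CC[C@H](Br)C(C)(C)[C@@]12CC[C@@](C)(OS(=O)(=O)[O-])[C@H](Br)C2.[Li+] | intermediate (not isolated)
24 | (4S,6S,8R,9R)-4,8-dibromo-9-hydroxy-5,5,9-trimethylspiro[5.5]undecan-1-one | O=C1CC[C@H](Br)C(C)(C)[C@@]12CC[C@@](C)(O)[C@H](Br)C2 | intermediate
25 | (2R,3R,6R,8S)-2,8-dibromo-3,7,7-trimethyl-11-methylidenespiro[5.5]undecan-3-ol | C=C1CC[C@H](Br)C(C)(C)[C@@]12CC[C@@](C)(O)[C@H](Br)C2 | target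

**Step count**
Total steps: 15. Longest linear sequence: 15 steps (1 → 25); 8 and 11 are bought.

**Steps most likely to fail**

Step 6. The conjugate addition at C7, next to the gem-dimethyl carbon, may be slow and poorly face-selective (catalyst and C5 centre mismatched), and the formyl group may be lost by retro-Claisen cleavage during the amine-mediated closure. Fallback with covalent stereocontrol, setting out from 10: condensation with D-valine diethylamide (or its antipode, whichever is matched; molecular sieves, CH2Cl2) should give the Z-enaminone F1. Cu(OAc)2·H2O (5 mol %) and 11 in acetone at rt should then add C7 to the vinyl ketone within a copper chelate whose isopropyl group shields one face, giving the imine adduct F2. Hydrolysis with 1 M HCl in THF releases the auxiliary and comes back to the route at 12, which is closed to 13 with pyrrolidine and AcOH as in step 6.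

Step 11. The neopentylic alkoxyphosphonium ion may ionise, with 1,2-alkyl shift or elimination, before bromide can attack from the rear. Fallback with separate sulfonate activation, setting out from 17: Tf2O and 2,6-lutidine in CH2Cl2 at −40 °C should give the secondary triflate F3. Soluble bromide (Bu4NBr, toluene, 0 °C → rt) then displaces it with inversion in a non-ionising medium and comes back to the route at 18.

Step 14. Rearside attack of bromide at C11, beside the quaternary C10, may be slow enough for elimination or ionisation of the tertiary C10–O bond to take over. Fallback with reversible opening under thermodynamic control, setting out from 20: HC(OMe)3 with PPTS should give the cyclic methyl orthoformate F4. Acetyl bromide in CH2Cl2 at 0 °C ionises it to the cis-fused dioxolanylium bromide; attack of bromide at C10 gives a trans-diaxial tertiary bromide that re-ionises, whereas attack at C11 gives the stable trans-diequatorial bromo formate F5. KHCO3 in MeOH removes the formyl group and comes back to the route at 24.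

**Further compounds**
F1 | step 6 | Z-enaminone of 10 with D-valine diethylamide | CC(C)[C@@H](N/C=C1\C(=O)CC[C@@H](O[Si](C)(C)C(C)(C)C)C1(C)C)C(=O)N(CC)CC
F2 | step 6 | imine of Michael adduct 12 with D-valine diethylamide | O=C1CC[C@@H](O[Si](C)(C)C(C)(C)C)C(C)(C)[C@@]1(C=N[C@H](C(C)C)C(=O)N(CC)CC)CCC(C)=O
F3 | step 11 | (4R,6S)-5,5,9-trimethyl-1-oxospiro[5.5]undec-8-en-4-yl trifluoromethanesulfonate | O=C1CC[C@@H](OS(=O)(=O)C(F)(F)F)C(C)(C)[C@@]12CCC(C)=CC2
F4 | step 14 | cyclic methyl orthoformate of diol 20 (both configurations at the orthoester carbon) | O=C1CC[C@H](Br)C(C)(C)[C@@]12CC[C@@](C)(OC(OC)O3)[C@@H]3C2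
F5 | step 14 | (4S,6S,8R,9R)-4,8-dibromo-5,5,9-trimethyl-1-oxospiro[5.5]undecan-9-yl formate | O=C1CC[C@H](Br)C(C)(C)[C@@]12CC[C@@](C)(OC=O)[C@H](Br)C2
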